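The plan rests on cutting the O1–C8a aryl ether of ring C. In the target both carbons flanking C4a, namely C8a and C5, carry oxygen and both lie ortho to the C4 ketone, so a symmetric 2,6-difluoro-4-methoxybenzoyl unit can stand in for ring A. The precursor is an open 1,3-diketone that joins this unit to a 2,5-bis(benzyloxy)-3,4-dimethoxyphenyl ketone (ring B). Mild base turns it into an enolate whose oxygen displaces one fluoride. This closes the pyranone in one operation and leaves the other fluoride at C5, peri to the ketone, ready for exchange with benzyl alkoxide. One hydrogenolysis then frees all three phenols.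

Key step: step 7

Remark: flavone numbering (O1, C2, C3, C4, C4a, C5 to C8, C8a; primed numbers for ring B) is used throughout, and the 1,3-diketone is drawn in its diketo form although it should exist largely as the chelated enol; the target has no stereocentre.

Step 1
Reactants: 1 2,3-dimethoxyphenol
Product: 2 2,3-dimethoxy-1,4-benzoquinone
Conditions: (KSO3)2NO (2.2 equiv), KH2PO4 buffer, H2O/acetone, 0 °C to rt
Reagents that add atoms: potassium nitrosodisulfonate, [K+].[K+].[O-]S(=O)(=O)N([O])S(=O)(=O)[O-]
Why: Teuber oxidation, in which one nitrosodisulfonate radical removes the phenolic hydrogen and a second delivers oxygen to the unsubstituted para carbon, the normal outcome for a phenol whose para position is free.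

Step 2
Reactants: 2 2,3-dimethoxy-1,4-benzoquinone
Product: 4 1,4-bis(benzyloxy)-2,3-dimethoxybenzene, via hydroquinone 3 (not isolated)
Conditions: Na2S2O4, EtOAc/H2O, rt, N2; phase cut, solvent swap to DMF; BnBr (2.4 equiv), K2CO3 (3 equiv), 50 °C
Reagents that add atoms: benzyl bromide, BrCc1ccccc1
Why: Dithionite reduction of the quinone followed by a double Williamson ether synthesis, with the electron-rich hydroquinone carried on under nitrogen so that air cannot oxidise it back.

Step 3
Reactants: 4 1,4-bis(benzyloxy)-2,3-dimethoxybenzene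
Product: 5 1,4-bis(benzyloxy)-5-bromo-2,3-dimethoxybenzene (the same as 1-bromo-2,5-bis(benzyloxy)-3,4-dimethoxybenzene)
Conditions: NBS (1.0 equiv), MeCN, 0 °C to rt, dark
Reagents that add atoms: N-bromosuccinimide, O=C1CCC(=O)N1Br
Why: Electrophilic aromatic bromination, in which the two free ring positions of 4 are equivalent by symmetry and each is ortho to a benzyloxy and para to a methoxy group, so only one monobromide can form and the bromine then slows a second substitution.

Step 4
Reactants: 5 1,4-bis(benzyloxy)-5-bromo-2,3-dimethoxybenzene; 6 N-methoxy-N-methylacetamide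
Product: 8 1-[2,5-bis(benzyloxy)-3,4-dimethoxyphenyl]ethanone, via aryllithium 7 (not isolated)
Conditions: n-BuLi (1.05 equiv), THF, −78 °C; then 6 (1.3 equiv), −78 to 0 °C; 1 M HCl quench
Reagents that add atoms: none
Why: Bromine–lithium exchange at −78 °C is faster than deprotonation of the benzylic CH2 groups, and acylation of the aryllithium with the Weinreb amide (Weinreb ketone synthesis) stops at the methyl ketone.

Step 5
Reactants: 9 2,6-difluoro-4-methoxybenzoic acid
Product: 10 2,6-difluoro-4-methoxybenzoyl chloride
Conditions: (COCl)2 (1.3 equiv), DMF (cat.), CH2Cl2, 0 °C to rt; evaporate, use crude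
Reagents that add atoms: oxalyl chloride, O=C(Cl)C(=O)Cl
Why: Standard acid chloride formation with oxalyl chloride under DMF catalysis (Vilsmeier-type activation), to which the aryl fluorides and the methyl ether are inert.

Step 6
Reactants: 8 1-[2,5-bis(benzyloxy)-3,4-dimethoxyphenyl]ethanone; 10 2,6-difluoro-4-methoxybenzoyl chloride
Product: 12 1-(2,6-difluoro-4-methoxyphenyl)-3-[2,5-bis(benzyloxy)-3,4-dimethoxyphenyl]propane-1,3-dione, via lithium enolate 11 (not isolated)
Conditions: LiN(SiMe3)2 (2.2 equiv), THF, −78 °C; then 10 (1.05 equiv), −78 to −20 °C; cold 1 M HCl quench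
Reagents that add atoms: none
Why: Crossed Claisen-type C-acylation of a lithium enolate with a non-enolisable aroyl chloride, in which the second equivalent of base holds the more acidic diketone as its chelated lithium salt and so blocks diacylation, while the low temperature leaves both fluorides untouched.

Step 7
Reactants: 12 1-(2,6-difluoro-4-methoxyphenyl)-3-[2,5-bis(benzyloxy)-3,4-dimethoxyphenyl]propane-1,3-dione
Product: 15 2-[2,5-bis(benzyloxy)-3,4-dimethoxyphenyl]-5-fluoro-7-methoxy-4H-chromen-4-one, via potassium enolate 13 (not isolated), via Meisenheimer adduct 14 (not isolated)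
Conditions: K2CO3 (2 equiv), dry DMF, 70–80 °C, N2
Reagents that add atoms: none
Why: K2CO3 converts 12 into the Z-enolate 13, whose oxygen on the ring B side adds to C8a, a fluorine-bearing carbon ortho to the aroyl ketone, to give Meisenheimer adduct 14 with the charge resting on C4a and the C4 carbonyl oxygen, and expulsion of fluoride restores the aromaticity of ring A (addition–elimination SNAr). The closest known reaction type is the base-mediated, metal-free intramolecular O-arylation of 1-(2-haloaryl)-1,3-diketones to chromones and flavones. Ring C closes as a six-membered ring, and because the C8a=C4a π bond that takes up the electrons lies inside the new ring, the addition is a 6-endo-trig closure, an intramolecular oxa-Michael addition to the C8a=C4a–C4=O unit. No stereocentre is created in 15, since the tetrahedral C8a of 14 becomes planar again when fluoride leaves. Site selectivity is built into 12: rotation about the aryl–carbonyl bond makes the two fluorines equivalent, attack through C3 or through the other enolate oxygen would need a four-membered ring, closure onto C2' of ring B would have to expel benzyl oxide from an electron-rich ring, and the methoxy group of ring A is meta to the carbon attacked and so does not enrich it. The second fluoride survives because ring closure uses up the only nucleophile tethered to ring A and carbonate is too poor a nucleophile to attack C5 at this temperature.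

Step 8
Reactants: 15 2-[2,5-bis(benzyloxy)-3,4-dimethoxyphenyl]-5-fluoro-7-methoxy-4H-chromen-4-one
Product: 16 5-(benzyloxy)-2-[2,5-bis(benzyloxy)-3,4-dimethoxyphenyl]-7-methoxy-4H-chromen-4-one
Conditions: BnOH (1.3 equiv), NaH (1.2 equiv), dry THF/DMF, 0 °C to rt
Reagents that add atoms: benzyl alcohol, OCc1ccccc1
Why: Intermolecular SNAr, favoured because C5 is ortho to C4a and thus conjugated with the C4 ketone, both oxygen donors of ring A (7-OMe and O1) are meta to C5, fluoride is by far the best leaving group present, and any addition of alkoxide at C2 is reversible under anhydrous conditions.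

Step 9
Reactants: 16 5-(benzyloxy)-2-[2,5-bis(benzyloxy)-3,4-dimethoxyphenyl]-7-methoxy-4H-chromen-4-one
Product: 17 2-(2,5-dihydroxy-3,4-dimethoxyphenyl)-5-hydroxy-7-methoxy-4H-chromen-4-one (CNP0170944.0)
Conditions: H2 (1 atm), 10% Pd/C, EtOAc/MeOH, rt; filtration and concentration under argon
Reagents that add atoms: none
Why: Catalytic hydrogenolysis of the three aryl benzyl ethers under one atmosphere of hydrogen, conditions under which the methyl ethers and the pyranone C2=C3 bond are normally kept, with air excluded because ring B of the product is a hydroquinone.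

Compound list
1 | 2,3-dimethoxyphenol | COc1cccc(O)c1OC | starting material
2 | 2,3-dimethoxy-1,4-benzoquinone | COC1=C(OC)C(=O)C=CC1=O | intermediate
3 | 2,3-dimethoxybenzene-1,4-diol (not isolated) | COc1c(O)ccc(O)c1OC | intermediate
4 | 1,4-bis(benzyloxy)-2,3-dimethoxybenzene | COc1c(OCc2ccccc2)ccc(OCc2ccccc2)c1OC | intermediate
5 | 1,4-bis(benzyloxy)-5-bromo-2,3-dimethoxybenzene | COc1c(OC)c(OCc2ccccc2)c(Br)cc1OCc1ccccc1 | intermediate
6 | N-methoxy-N-methylacetamide | CC(=O)N(C)OC | starting material
7 | [2,5-bis(benzyloxy)-3,4-dimethoxyphenyl]lithium (not isolated) | [Li]c1cc(OCc2ccccc2)c(OC)c(OC)c1OCc1ccccc1 | intermediate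
8 | 1-[2,5-bis(benzyloxy)-3,4-dimethoxyphenyl]ethanone | CC(=O)c1cc(OCc2ccccc2)c(OC)c(OC)c1OCc1ccccc1 | intermediate
9 | 2,6-difluoro-4-methoxybenzoic acid | COc1cc(F)c(C(=O)O)c(F)c1 | starting material
10 | 2,6-difluoro-4-methoxybenzoyl chloride | COc1cc(F)c(C(=O)Cl)c(F)c1 | intermediate
11 | lithium enolate of 8 (not isolated) | [Li+].C=C([O-])c1cc(OCc2ccccc2)c(OC)c(OC)c1OCc1ccccc1 | intermediate
12 | 1-(2,6-difluoro-4-methoxyphenyl)-3-[2,5-bis(benzyloxy)-3,4-dimethoxyphenyl]propane-1,3-dione | COc1cc(F)c(C(=O)CC(=O)c2cc(OCc3ccccc3)c(OC)c(OC)c2OCc2ccccc2)c(F)c1 | intermediate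
13 | potassium (Z)-enolate of 12, oxygen anion on the ring B side (not isolated) | [K+].COc1cc(F)c(C(=O)/C=C(\[O-])c2cc(OCc3ccccc3)c(OC)c(OC)c2OCc2ccccc2)c(F)c1 | intermediate
14 | Meisenheimer adduct, potassium salt, tetrahedral C8a bearing F and O1 (racemic, transient, not isolated) | [K+].COC1=CC2(F)OC(=CC([O-])=C2C(F)=C1)c1cc(OCc2ccccc2)c(OC)c(OC)c1OCc1ccccc1 | intermediate
15 | 2-[2,5-bis(benzyloxy)-3,4-dimethoxyphenyl]-5-fluoro-7-methoxy-4H-chromen-4-one | COc1cc(F)c2c(=O)cc(-c3cc(OCc4ccccc4)c(OC)c(OC)c3OCc3ccccc3)oc2c1 | intermediate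
16 | 5-(benzyloxy)-2-[2,5-bis(benzyloxy)-3,4-dimethoxyphenyl]-7-methoxy-4H-chromen-4-one | COc1cc(OCc2ccccc2)c2c(=O)cc(-c3cc(OCc4ccccc4)c(OC)c(OC)c3OCc3ccccc3)oc2c1 | intermediate
17 | 2-(2,5-dihydroxy-3,4-dimethoxyphenyl)-5-hydroxy-7-methoxy-4H-chromen-4-one | COc1cc(O)c2c(=O)cc(-c3cc(O)c(OC)c(OC)c3O)oc2c1 | target

Total step count: 9. Longest linear sequence: 8 (steps 1 to 4, then 6 to 9). Step 5 is a one-step side branch.

Steps most likely to fail

**Step 7.**
- The ring closure may be too slow. The para methoxy group weakens the ketone as an acceptor, and the two ortho fluorines twist the ketone out of the plane of ring A.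
- Harsher heating would then favour two side processes. One is retro-Claisen cleavage of the diketone by traces of water. The other is displacement of fluoride by dimethylamine released as DMF breaks down.
- The fallback sets out from 5 and comes back at 16. It closes ring C from the other side, through the O1–C2 bond, with a ring A phenol in place of a fluoride.
- Bromine–lithium exchange of 5 (through 7) and a DMF quench should give 2,5-bis(benzyloxy)-3,4-dimethoxybenzaldehyde F1.
- Monobenzylation of commercial 1-(2,6-dihydroxy-4-methoxyphenyl)ethanone (BnBr, K2CO3, acetone) should give 1-[2-(benzyloxy)-6-hydroxy-4-methoxyphenyl]ethanone F2. The remaining hydroxyl is held back by its hydrogen bond to the ketone.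
- Claisen–Schmidt condensation of the two (KOH, EtOH, rt) should give (E)-1-[2-(benzyloxy)-6-hydroxy-4-methoxyphenyl]-3-[2,5-bis(benzyloxy)-3,4-dimethoxyphenyl]prop-2-en-1-one F3.
- Oxidative cyclisation of this 2'-hydroxychalcone with catalytic I2 in DMSO at about 120 °C should give 16 directly, so that steps 5 to 8 fall away.

**Step 6.**
- The enolate may be acylated on oxygen in place of carbon.
- Proton transfer from the product may quench unreacted enolate.
- The amide base may consume the acid chloride.
- The fallback sets out from 8 and comes back at 12. It replaces the acylation by an aldol addition and an oxidation, so the choice between oxygen and carbon does not arise.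
- Enolate 11, made with one equivalent of LiN(SiMe3)2, is added at −78 °C to commercial 2,6-difluoro-4-methoxybenzaldehyde. This should give racemic 1-[2,5-bis(benzyloxy)-3,4-dimethoxyphenyl]-3-(2,6-difluoro-4-methoxyphenyl)-3-hydroxypropan-1-one F4.
- Dess–Martin periodinane in CH2Cl2 should then oxidise the alcohol to 12.

**Step 8.**
- Addition of the alkoxide at C2 may lead to opening and cleavage of the pyranone if moisture is present.
- Displacement at C5 may stay incomplete.
- The fallback sets out from 8 and comes back at 16. It puts the benzyloxy group in before ring closure, on a substrate with no pyranone to attack.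
- Commercial 2,6-difluoro-4-methoxybenzaldehyde with one equivalent of NaOCH2Ph (BnOH, NaH, THF, 0 °C) should give 2-(benzyloxy)-6-fluoro-4-methoxybenzaldehyde F5.
- Aldol addition of enolate 11 should give racemic 3-[2-(benzyloxy)-6-fluoro-4-methoxyphenyl]-1-[2,5-bis(benzyloxy)-3,4-dimethoxyphenyl]-3-hydroxypropan-1-one F6.
- Dess–Martin oxidation should give 1-[2-(benzyloxy)-6-fluoro-4-methoxyphenyl]-3-[2,5-bis(benzyloxy)-3,4-dimethoxyphenyl]propane-1,3-dione F7.
- The same enolate SNAr closure (K2CO3, DMF) on the single remaining fluoride should give 16.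

Further compounds
F1 | step 7 | 2,5-bis(benzyloxy)-3,4-dimethoxybenzaldehyde | O=Cc1cc(OCc2ccccc2)c(OC)c(OC)c1OCc1ccccc1
F2 | step 7 | 1-[2-(benzyloxy)-6-hydroxy-4-methoxyphenyl]ethanone | CC(=O)c1c(O)cc(OC)cc1OCc1ccccc1
F3 | step 7 | (E)-1-[2-(benzyloxy)-6-hydroxy-4-methoxyphenyl]-3-[2,5-bis(benzyloxy)-3,4-dimethoxyphenyl]prop-2-en-1-one | COc1cc(O)c(C(=O)/C=C/c2cc(OCc3ccccc3)c(OC)c(OC)c2OCc2ccccc2)c(OCc2ccccc2)c1
F4 | step 6 | 1-[2,5-bis(benzyloxy)-3,4-dimethoxyphenyl]-3-(2,6-difluoro-4-methoxyphenyl)-3-hydroxypropan-1-one (racemic) | COc1cc(F)c(C(O)CC(=O)c2cc(OCc3ccccc3)c(OC)c(OC)c2OCc2ccccc2)c(F)c1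
F5 | step 8 | 2-(benzyloxy)-6-fluoro-4-methoxybenzaldehyde | COc1cc(F)c(C=O)c(OCc2ccccc2)c1
F6 | step 8 | 3-[2-(benzyloxy)-6-fluoro-4-methoxyphenyl]-1-[2,5-bis(benzyloxy)-3,4-dimethoxyphenyl]-3-hydroxypropan-1-one (racemic) | COc1cc(F)c(C(O)CC(=O)c2cc(OCc3ccccc3)c(OC)c(OC)c2OCc2ccccc2)c(OCc2ccccc2)c1
F7 | step 8 | 1-[2-(benzyloxy)-6-fluoro-4-methoxyphenyl]-3-[2,5-bis(benzyloxy)-3,4-dimethoxyphenyl]propane-1,3-dione | COc1cc(F)c(C(=O)CC(=O)c2cc(OCc3ccccc3)c(OC)c(OC)c2OCc2ccccc2)c(OCc2ccccc2)c1
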